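## Analysis of the target

1. Atoms are numbered in the order of the SMILES string: C1–C3 isopropyl (C2 is the methine), C4, C5, C6, C7, C8, C9, C10 (methyl on C9), C11 to C19, C20 (methyl on C19).
2. The skeleton is a trans-decalin (ring A: C8, C9, C16, C17, C18, C19; ring B: C7, C8, C9, C11, C12, C13). It is fused through the bond C7–C13 to a bicyclo[2.2.1]heptane (ring C: C4, C5, C6, C7, C13; ring D: C6, C7, C13, C14, C15), so ring B holds both the one-carbon bridge C7 and the bridgehead C13.
3. There are nine stereocentres (C4, C6, C7, C8, C9, C13, C15, C16, C19). C9 and C13 are all-carbon quaternary and C19 is a tertiary carbinol.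
4. One face of the decalin carries H7, the axial methyl C10, the axial hydroxyl on C19 and the equatorial bromine on C16, and the other face carries H8. C8 leans over the bridge C14–C15 and H7 over the bridge C4–C5, and both the isopropyl group on C4 and the hydroxyl on C15 are exo.
5. The sensitive points are the secondary neopentyl C16–Br bond (reducible, and closed to substitution), the tertiary alcohol (dehydration) and the norbornyl frame (Wagner–Meerwein shifts under cationic conditions).
6. Four problems are hard. They are the 1,7-annulated norbornane with its bridgehead quaternary centre C13 next to C4; the exo isopropyl group, since any delivery of hydrogen to C4 arrives exo and would leave it endo; the equatorial bromide; and the axial C19 hydroxyl, which is the opposite of what anti addition to an E olefin gives.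
7. The first inviting feature is in ring D. Its only oxygen sits on C15, next to the CH bridgehead C6 and 1,4 to C4 across the boat C13–C4–C5–C6–C15–C14. This is the retron of a cyclopent-2-enone (C15=O, C14=C13) whose 2-silyloxycyclopentadiene takes up the two-carbon bridge C4–C5 across C13 and C6.
8. The second feature is C19. With its methyl, its hydroxyl, the chain C18–C17–C16 and the carbon C8, it is atom for atom the carbinol end of linalool, so this stereocentre can be bought, kept, and used to relay the other eight.

## Retrosynthetic reasoning

**24 ⇒ 23 (no skeletal bond; H on C16/C17 and on the isopropyl group).** The bromide cannot be installed by substitution, so C16 is traced back to the bromoalkene C16(Br)=C17 of 23. A C16 radical that already carries bromine takes its hydrogen axially, anti to C10, and bromine ends up equatorial. The isopropyl group is traced to an isopropenyl group, so one hydrogen-atom-transfer hydrogenation finishes both sites.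

**23 ⇒ 22 ⇒ 21 ⇒ 19 (oxidation levels at C15 and C16).** The exo alcohol comes from the C15 ketone, whose exo face is covered by C8. The bromoalkene comes from the C16 ketone through enol triflate 21. The two ketones of 19 differ enough in their enolisation for this to work: C16 can only enolise towards C17, and C15 only into a strained bicycloheptene enolate at the neopentyl C14.

**19 ⇒ 18 (bond C4–C2).** The last bond made at C4 must be the carbon–carbon bond, because whatever arrives last at a norbornyl C2-type centre arrives exo. Cutting C4–C2 leads to the redox-active ester 18. Its planar C4 radical couples on the exo face, so the C4 configuration of 18 does not matter.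

**18 ⇒ 12 + 15 (bonds C13–C4 and C6–C5; key disconnection).** Both bonds of the bridge C4–C5 are cut at once. This removes ring C, the whole bicyclo[2.2.1]heptane, the quaternary centre C13 and the stereocentre C6, and leaves a flat cyclopentenone 12 and the acrylate 15. The cut belongs here because C15 carries the oxygen that turns ring D into a 2-silyloxycyclopentadiene (16). The donor on C15 and the alkyl group on C13 ask for the same regiochemistry, and the single sp3 atom of the diene, C7, carries C8 on one face and only H on the other. The forward reaction must intercept 16 before a [1,5]-hydrogen shift occurs.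

**12 ⇒ 10 (bonds C13–C7, C14–C15, C15–C6).** Rings B and D are removed together in a Pauson–Khand sense. The but-3-ynyl arm on C9 supplies C11–C14, the vinyl group on C8 supplies C7 and C6, and a carbonyl ligand of the cobalt complex 11 becomes C15. The precursor is the monocyclic 10, whose two arms are trans-diequatorial on ring A. Two operations therefore turn one ring into four.

**10 ⇒ 6 + 8, and 6 ⇒ 4 (bonds C9–C11 and C8–C7).** The vicinal pair C8/C9 is the α,β-pair of the 2-methylcyclohexenone 4. A vinyl nucleophile delivered by the C19 alkoxide sets C8 cis to the oxygen. The regiodefined enolate held in 6 is then alkylated by 8 on the face opposite to both the vinyl group and the silyl ether, which sets C9.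

**4 ⇒ 3 ⇒ 1 (bond C8=C9; oxygen on C16).** Ring A is opened at its double bond by a metathesis cut to give dienone 3. This is (R)-linalool 1 oxidised at C16 with allylic transposition of its trisubstituted olefin. C19 has the R configuration in both 1 and 24, with the same order of priorities.

**Side branches.** 8 comes from 7, and 15 comes from 13 and 14, one step each.

## Alternatives that were turned down

**Alternative 1:** (textbook) Cut C5–C6 last and build rings A/B by Robinson annulation.
- Route: the enantiopure bicyclic enedione A1 would be reductively alkylated at C7 and closed by aldol condensation to ring D. It would then be extended at C13 by conjugate addition, and the keto tosylate A2 would be closed to the norbornanone by intramolecular enolate alkylation.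
- C19 is an unactivated methylene in A1. An oxygen placed there beforehand is a γ-leaving group and would be expelled under the dissolving-metal alkylation.
- C13 and C4 would have to be set together on an open side chain, with nothing to control C4.
- The C16 oxygen of A1 can only become bromide by a backside attack that runs into the axial C10 methyl.
- The protecting-group and redox traffic among three carbonyl groups pushes the count well beyond twenty steps.

**Alternative 2:** (biomimetic) Cut C8–C9 in a transannular sense.
- Route: the norbornane-fused (E,E)-cyclodecadiene A3 would be treated with an electrophilic bromine source. C8 would attack the bromonium-activated C9, and the C19 cation would be captured by an oxygen nucleophile, setting C16, C9, C8 and C19 at once.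
- Anti addition across the E C8=C19 olefin places the oxygen equatorially, which gives the C19 epimer of the target. A Z olefin would instead give the cis-decalin.
- The face of bromonium formation is controlled only by the conformers of the macrocycle.
- A3 still contains the complete norbornane with C13, C4, C6, C7 and C15, plus a strained ten-membered ring that must be closed onto the bond C7–C13. The precursor is therefore no simpler than the product.

**Alternative 3:** Cut C13–C14 by C–H functionalisation.
- Route: the diazoketone A4, a 6-6-5 tricycle with a trans B/C fusion, would give a metal carbene at C14 under a dirhodium carboxylate catalyst. The carbene would insert into the tertiary C13–H bond with retention, forging the quaternary centre and ring D.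
- The carbene sees three tertiary C–H bonds through five-membered transition states: C13–H, C4–H (which gives an isomeric norbornanone) and C8–H. Nothing in A4 favours the most hindered of them.
- A4 itself carries eight stereocentres, including the exo-type isopropyl group and the bromide, so the hard problems are only moved to an earlier stage.

Key step: step 8

Assumption: commercial (R)-(−)-linalool is taken as enantiomerically pure, and 17, 18, F2 and F3 are drawn as the endo C4 epimers although both C4 epimers are carried into step 9, where this centre is erased.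

## Steps

Step 1
Reactants: 1 (R)-(−)-linalool
Product: 3 (6R)-6-hydroxy-2,6-dimethylocta-1,7-dien-3-one, via allylic hydroperoxide 2 (not isolated)
Conditions: O2 (1 atm), tetraphenylporphyrin (cat.), visible light, Ac2O, pyridine, DMAP (cat.), CH2Cl2, 0 °C
Reagents that add atoms: dioxygen, O=O
Why: Schenck ene reaction of singlet oxygen with the trisubstituted olefin (the monosubstituted vinyl group is inert), followed by Kornblum–DeLaMare-type dehydration of the acetylated secondary hydroperoxide 2 to the isopropenyl ketone. The regioisomeric tertiary hydroperoxide cannot dehydrate and is separated by chromatography; C19 is not touched.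

Step 2
Reactants: 3 (6R)-6-hydroxy-2,6-dimethylocta-1,7-dien-3-one
Product: 4 (4R)-4-hydroxy-2,4-dimethylcyclohex-2-en-1-one
Conditions: second-generation Hoveyda–Grubbs catalyst (cat.), CH2Cl2, 40 °C
Reagents that add atoms: none
Why: Ring-closing metathesis joins C8 and C9 and closes ring A as a six-membered 2-methylcyclohexenone; the catalyst loads on the vinyl carbinol and closes onto the 1,1-disubstituted enone olefin with loss of a volatile alkene.

Step 3
Reactants: 4 (4R)-4-hydroxy-2,4-dimethylcyclohex-2-en-1-one
Product: 6 (3S,4R)-3-ethenyl-2,4-dimethyl-1,4-bis(trimethylsilyloxy)cyclohex-1-ene (vinyl cis to the C4 oxygen), via magnesium alkoxide enolate 5 (not isolated)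
Conditions: CH2=CHMgBr (excess), THF, −78 to 0 °C; then Me3SiCl, Et3N, DMPU, −78 °C to rt
Reagents that add atoms: vinylmagnesium bromide, C=C[Mg]Br; chlorotrimethylsilane, C[Si](C)(C)Cl
Why: Alkoxide-directed (ligand-assisted) 1,4-addition of a Grignard reagent to a 4-oxido enone: the magnesium alkoxide on C19 binds the reagent and delivers the vinyl group to C8 on its own face, which sets C8 with C7 cis to the C19 oxygen. Silylation stores the tetrasubstituted enolate C9=C16 regiospecifically and protects the tertiary alcohol.

Step 4
Reactants: 7 but-3-yn-1-ol
Product: 8 but-3-yn-1-yl trifluoromethanesulfonate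
Conditions: Tf2O, pyridine, CH2Cl2, −78 to 0 °C
Reagents that add atoms: trifluoromethanesulfonic anhydride, O=S(=O)(OS(=O)(=O)C(F)(F)F)C(F)(F)F
Why: Standard triflation of a primary alcohol; the triflate is chosen because homopropargylic halides are too slow for a hindered tetrasubstituted enolate and tend to eliminate.

Step 5
Reactants: 6 (3S,4R)-3-ethenyl-2,4-dimethyl-1,4-bis(trimethylsilyloxy)cyclohex-1-ene; 8 but-3-yn-1-yl trifluoromethanesulfonate
Product: 10 (2S,3S,4R)-2-(but-3-yn-1-yl)-3-ethenyl-2,4-dimethyl-4-(trimethylsilyloxy)cyclohexan-1-one, via lithium enolate 9 (not isolated)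
Conditions: MeLi, THF, 0 °C; then 8, DMPU, −78 to 0 °C
Reagents that add atoms: none
Why: Cleavage of the silyl enol ether with methyllithium regenerates the enolate only at C9, and SN2 alkylation creates the quaternary centre. The vinyl group on C8 and the silyl ether on C19 both cover the same face, so C11 enters from the other face; this sets C9 with C10 cis to C7 and to the C19 oxygen and makes the two arms trans.

Step 6
Reactants: 10 (2S,3S,4R)-2-(but-3-yn-1-yl)-3-ethenyl-2,4-dimethyl-4-(trimethylsilyloxy)cyclohexan-1-one
Product: 12 tricyclic cyclopentenone (trans-decalin A/B; ring D = cyclopent-2-enone with C15=O and C14=C13 fused at C7–C13; C16 ketone; C19 OSiMe3; H7 anti to H8), via alkyne hexacarbonyldicobalt complex 11 (not isolated)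
Conditions: Co2(CO)8, CH2Cl2, rt; then N-methylmorpholine N-oxide, rt
Reagents that add atoms: dicobalt octacarbonyl (source of C15=O), [Co].[Co].[C-]#[O+].[C-]#[O+].[C-]#[O+].[C-]#[O+].[C-]#[O+].[C-]#[O+].[C-]#[O+].[C-]#[O+]
Why: Intramolecular Pauson–Khand reaction of a 1,7-enyne: C13–C7, C14–C15 and C15–C6 form, closing ring B (six-membered) and ring D (five-membered), with the terminal alkyne carbon ending up α to the carbonyl as usual. The trans-diequatorial arms and the quaternary C9 pre-organise the enyne. C7 is set by the chair of the nascent ring B (C6 equatorial, H7 axial and anti to H8), and it is also the thermodynamic epimer at this γ-position.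

Step 7
Reactants: 13 N-hydroxyphthalimide; 14 acryloyl chloride
Product: 15 N-(acryloyloxy)phthalimide
Conditions: Et3N, CH2Cl2, 0 °C
Reagents that add atoms: none
Why: Simple O-acylation; it gives an acrylate that is a stronger dienophile than an alkyl acrylate and already carries the redox-active ester needed in step 9.

Step 8
Reactants: 12 tricyclic cyclopentenone; 15 N-(acryloyloxy)phthalimide
Product: 18 tetracyclic diketo N-acyloxyphthalimide ester (norbornan-2-one with C15=O, C16=O, free C19 OH, ester on C4), via silyloxycyclopentadiene 16 (not isolated), via norbornene cycloadduct 17 (not isolated)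
Conditions: TBSOTf (excess), Et3N, CH2Cl2, −78 to 0 °C; then 15, 0 °C to rt; then 1 M HCl, THF, rt
Reagents that add atoms: none
Why: Soft enolisation removes an α′ proton at C6 of the O-silylated enone and gives the cross-conjugated 2-silyloxy-5H-cyclopentadiene 16 (C6=C15–C14=C13, sp3 C7), the C16 ketone being masked in passing as its silyl enol ether; 16 then undergoes a concerted, asynchronous, normal-electron-demand Diels–Alder reaction with 15. The closest known reaction type is the Diels–Alder reaction of 5-alkyl-2-silyloxycyclopentadienes made from 4-substituted cyclopentenones, in which the silyloxy group slows the [1,5]-hydrogen shift enough for interception at or below room temperature. The bonds C6–C5 and C13–C4 form in one intermolecular suprafacial [4+2] event across the diene termini, which closes ring C (five-membered: C4, C5, C6, C7, C13) and the six-membered boat C13–C4–C5–C6–C15–C14, that is, the whole bicyclo[2.2.1]heptane. For the regiochemistry, the largest HOMO coefficient lies on C6, the silyl enol ether terminus, which bonds to the acrylate β-carbon C5, and the alkyl group on C13 also wants the carboxyl-bearing C4 next to itself, so both substituents ask for the same isomer. C13 (quaternary) and C6 are set by the diene face: C8 with ring A stands on one face of the flat ring D and only H7 on the other, so the dienophile adds anti to C8, which puts the bridge C4–C5 syn to H7 and the bridge C14–C15 syn to C8 as in the target. C4 forms mainly endo but needs no control because step 9 erases it. The step needs α′- rather than γ-enolisation and a cycloaddition faster than the hydrogen shift; the electron-poor acrylate 15, used in excess at high concentration, serves the second demand. Aqueous acid then cleaves both silyl enol ethers and the tertiary silyl ether without harming the ester, and removes the C14=C15 double bond that would otherwise open a homoallyl/cyclopropylcarbinyl radical rearrangement in step 9.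

Step 9
Reactants: 18 tetracyclic diketo N-acyloxyphthalimide ester
Product: 19 tetracyclic diketone with exo isopropenyl group on C4 (C15=O, C16=O, C19 OH)
Conditions: CH2=C(CH3)MgBr, ZnCl2, LiCl, THF, 0 °C; then 18, Ni(acac)2 (cat.), 2,2′-bipyridine (cat.), THF/DMF, rt
Reagents that add atoms: isopropenylmagnesium bromide, C=C(C)[Mg]Br
Why: Nickel-catalysed decarboxylative alkenylation of a redox-active ester with an alkenylzinc reagent (Negishi type): single-electron reduction and loss of CO2 give a planar C4 radical, which the alkenylnickel species captures on the exo face because the bridge C14–C15 shields the endo face. Both C4 epimers of 18 therefore converge on the exo isopropenyl compound, which sets C4. The hindered ketones and the tertiary alcohol tolerate the organozinc reagent.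

Step 10
Reactants: 19 tetracyclic diketone with exo isopropenyl group
Product: 21 C16 enol triflate (C16(OTf)=C17; C15 ketone kept), via dipotassium alkoxide enolate 20 (not isolated)
Conditions: KHMDS (2.1 equiv), THF, −78 °C; then N-(5-chloropyridin-2-yl)bis(trifluoromethanesulfonimide), −78 to −20 °C
Reagents that add atoms: N-(5-chloropyridin-2-yl)bis(trifluoromethanesulfonimide), FC(F)(F)S(=O)(=O)N(c1ccc(Cl)cn1)S(=O)(=O)C(F)(F)F
Why: Enolate O-triflation; the first equivalent of base is taken by the tertiary alcohol. The C16 ketone enolises freely, and only towards C17, whereas the C15 ketone would need a strained bicyclo[2.2.1]heptene enolate at the neopentyl C14 (bridgehead C6 cannot enolise), so both kinetics and equilibration favour the C16 enolate.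

Step 11
Reactants: 21 C16 enol triflate
Product: 22 bromoalkene ketone (C16(Br)=C17; C15=O)
Conditions: LiBr, [Cp*Ru(MeCN)3]OTf (cat.), 1,3-dimethyl-2-imidazolidinone, 60 °C
Reagents that add atoms: lithium bromide, [Li+].[Br-]
Why: Ruthenium-catalysed exchange of a cyclic alkenyl triflate for bromide, a known transformation that keeps the position of the double bond and leaves ketone, alcohol and the 1,1-disubstituted olefin alone.

Step 12
Reactants: 22 bromoalkene ketone
Product: 23 bromoalkene diol (C15 exo OH, C19 OH, exo isopropenyl on C4)
Conditions: NaBH4, MeOH/THF, 0 °C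
Reagents that add atoms: none
Why: Hydride reduction of a 7-syn-substituted norbornan-2-one, the same case as camphor to isoborneol: C8 and H8 cover the exo face, hydride arrives endo, and the exo alcohol at C15 results. The alkenyl bromide is inert to borohydride.

Step 13
Reactants: 23 bromoalkene diol
Product: 24 target CNP0317598.2
Conditions: Mn(dpm)3 (cat.), PhSiH3, t-BuOOH, i-PrOH, rt
Reagents that add atoms: none
Why: Hydrogen-atom-transfer hydrogenation by a manganese hydride, a reaction type that reduces haloalkenes to haloalkanes without loss of halogen and tolerates free alcohols; hydrogen adds first to the open termini (C17 and the CH2 of the isopropenyl group) and gives the bromine-stabilised C16 radical and the tertiary C2 radical. The chair C16 radical takes its second hydrogen axially, from the face opposite to the axial C10 methyl, which leaves bromine equatorial and sets C16. The isopropyl group is completed in the same operation.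

## Compound list

1 | (R)-(−)-linalool, (3R)-3,7-dimethylocta-1,6-dien-3-ol | C=C[C@](C)(O)CCC=C(C)C | starting material
2 | (3R)-6-hydroperoxy-3,7-dimethylocta-1,7-dien-3-ol (both C6 epimers) | C=C[C@](C)(O)CCC(OO)C(C)=C | intermediate
3 | (6R)-6-hydroxy-2,6-dimethylocta-1,7-dien-3-one | C=C[C@](C)(O)CCC(=O)C(C)=C | intermediate
4 | (4R)-4-hydroxy-2,4-dimethylcyclohex-2-en-1-one | O=C1CC[C@@](C)(O)C=C1C | intermediate
5 | bis(bromomagnesium) alkoxide enolate of (3S,4R)-3-ethenyl-4-hydroxy-2,4-dimethylcyclohexanone | C=C[C@H]1C(C)=C(O[Mg]Br)CC[C@@]1(C)O[Mg]Br | intermediate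
6 | (3S,4R)-3-ethenyl-2,4-dimethyl-1,4-bis(trimethylsilyloxy)cyclohex-1-ene | C=C[C@H]1C(C)=C(O[Si](C)(C)C)CC[C@@]1(C)O[Si](C)(C)C | intermediate
7 | but-3-yn-1-ol | C#CCCO | starting material
8 | but-3-yn-1-yl trifluoromethanesulfonate | C#CCCOS(=O)(=O)C(F)(F)F | intermediate
9 | lithium enolate (C9=C16) of (3S,4R)-3-ethenyl-2,4-dimethyl-4-(trimethylsilyloxy)cyclohexanone | C=C[C@H]1C(C)=C(O[Li])CC[C@@]1(C)O[Si](C)(C)C | intermediate
10 | (2S,3S,4R)-2-(but-3-yn-1-yl)-3-ethenyl-2,4-dimethyl-4-(trimethylsilyloxy)cyclohexan-1-one | C=C[C@H]1[C@](C)(CCC#C)C(=O)CC[C@@]1(C)O[Si](C)(C)C | intermediate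
11 | alkyne hexacarbonyldicobalt complex of 10 | C=C[C@H]1[C@](C)(CCC#C)C(=O)CC[C@@]1(C)O[Si](C)(C)C.[Co].[Co].[C-]#[O+].[C-]#[O+].[C-]#[O+].[C-]#[O+].[C-]#[O+].[C-]#[O+] | intermediate
12 | tricyclic cyclopentenone (rings A, B, D; C15=O, C14=C13, C16=O, C19 OSiMe3; H7 anti to H8, H8 anti to C10) | O=C1C=C2CC[C@]3(C)C(=O)CC[C@@](C)(O[Si](C)(C)C)[C@H]3[C@@H]2C1 | intermediate
13 | N-hydroxyphthalimide | ON1C(=O)c2ccccc2C1=O | starting material
14 | acryloyl chloride | C=CC(Cl)=O | starting material
15 | N-(acryloyloxy)phthalimide | C=CC(=O)ON1C(=O)c2ccccc2C1=O | intermediate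
16 | 2-silyloxy-5H-cyclopentadiene (C6=C15(OTBS)–C14=C13, sp3 C7; C16(OTBS)=C17; C19 OSiMe3) | CC(C)(C)[Si](C)(C)OC1=C[C@H]2[C@H]3[C@](C)(CCC2=C1)C(O[Si](C)(C)C(C)(C)C)=CC[C@@]3(C)O[Si](C)(C)C | intermediate
17 | norbornene cycloadduct (C14=C15(OTBS); ester on C4 drawn endo; bridge C4–C5 syn to H7) | O=C(ON5C(=O)c6ccccc6C5=O)[C@H]1C[C@@H]2[C@H]3[C@H]4[C@](C)(CC[C@@]31C=C2O[Si](C)(C)C(C)(C)C)C(O[Si](C)(C)C(C)(C)C)=CC[C@@]4(C)O[Si](C)(C)C | intermediate
18 | tetracyclic diketo N-acyloxyphthalimide ester (C15=O, C16=O, C19 OH; ester on C4 drawn endo) | O=C(ON5C(=O)c6ccccc6C5=O)[C@H]1C[C@@H]2[C@H]3[C@H]4[C@](C)(CC[C@@]31CC2=O)C(=O)CC[C@@]4(C)O | intermediate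
19 | tetracyclic diketone with exo isopropenyl group on C4 | C=C(C)[C@@H]1C[C@@H]2[C@H]3[C@H]4[C@](C)(CC[C@@]31CC2=O)C(=O)CC[C@@]4(C)O | intermediate
20 | dipotassium C19 alkoxide / C16 enolate of 19 | C=C(C)[C@@H]1C[C@@H]2[C@H]3[C@H]4[C@](C)(CC[C@@]31CC2=O)C(O[K])=CC[C@@]4(C)O[K] | intermediate
21 | C16 enol triflate (C16(OTf)=C17, C15=O) | C=C(C)[C@@H]1C[C@@H]2[C@H]3[C@H]4[C@](C)(CC[C@@]31CC2=O)C(OS(=O)(=O)C(F)(F)F)=CC[C@@]4(C)O | intermediate
22 | bromoalkene ketone (C16(Br)=C17, C15=O) | C=C(C)[C@@H]1C[C@@H]2[C@H]3[C@H]4[C@](C)(CC[C@@]31CC2=O)C(Br)=CC[C@@]4(C)O | intermediate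
23 | bromoalkene diol (C15 exo OH) | C=C(C)[C@@H]1C[C@@H]2[C@H]3[C@H]4[C@](C)(CC[C@@]31C[C@H]2O)C(Br)=CC[C@@]4(C)O | intermediate
24 | CNP0317598.2 | CC(C)[C@@H]1C[C@@H]2[C@H]3[C@H]4[C@](C)(CC[C@@]31C[C@H]2O)[C@@H](Br)CC[C@@]4(C)O | target

## Step count and risk

Total step count: 13. Longest linear sequence: 11 steps from 1 (steps 1, 2, 3, 5, 6, 8, 9, 10, 11, 12, 13). Steps 4 and 7 are one-step side branches.

**Step 8 (key step).**
- Risk: enolisation may occur at a γ-position (C7 or C12) instead of C6. A [1,5]-hydrogen shift of the 5H-cyclopentadiene may outrun the bond formation at the fully substituted terminus C13, so that addition proceeds through another diene tautomer.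
- Fallback: it sets out from 12 (through 16) and returns at 18. It replaces the cycloaddition by two polar bond formations, the first at a temperature where sigmatropic shifts are frozen.
- 16 is treated at −78 °C with acrolein and catalytic Tf2NH (Mukaiyama–Michael addition at C6, anti to C8). Acidic work-up gives the C6-(3-oxopropyl) enone F1.
- Pyrrolidine/AcOH closes C4–C13 by an intramolecular enamine Michael addition, from the face on which the tether already sits, to the tetracyclic aldehyde F2.
- Pinnick oxidation gives the carboxylic acid F3, and coupling with 13 by N,N′-diisopropylcarbodiimide gives 18.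

**Step 3.**
- Risk: 1,2-addition to the C16 carbonyl may compete, or facial delivery may be lost, because the β-carbon C8 is neopentyl and the enone carries an α-methyl group.
- Fallback: it sets out from 4 and returns at 6, and uses a hydroxyl-bound aluminium acetylide instead of a Grignard reagent.
- Me2AlC≡CSiMe3 binds to the C19 oxygen and transfers the alkynyl group to C8 on the same face, giving the silylalkynyl ketone F4.
- K2CO3/MeOH gives the terminal alkyne F5, and semihydrogenation over Lindlar catalyst gives the vinyl ketone F6.
- Thermodynamic silylation (Me3SiCl, NaI, Et3N, MeCN) gives the more substituted silyl enol ether and the silyl ether, that is, 6.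

**Step 5.**
- Risk: the hindered tetrasubstituted enolate may undergo O-alkylation, cause E2 elimination of the homopropargylic triflate, or take a proton from the terminal alkyne, each of which consumes it.
- Fallback: it sets out from 6 and returns at 10, and replaces SN2 alkylation by conjugate addition and homologation.
- Mukaiyama–Michael addition of 6 to acrolein (BF3·OEt2, −78 °C) gives the keto aldehyde F7.
- The Ohira–Bestmann reagent (K2CO3, MeOH) gives the alkynyl hydroxy ketone F8 with loss of the silyl ether, and Me3SiCl/imidazole restores 10.

**Step 10.**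
- Risk: discrimination between the two ketones in the deprotonation may be insufficient, or the hindered triflate may exchange slowly in step 11.
- Fallback: it sets out from 19 and returns at 23. It separates the two carbonyl groups by redox chemistry and avoids the triflate.
- NaBH4 reduces both ketones to the triol F9 (C15 exo OH, C16 equatorial OH).
- A nitroxyl oxidation (TEMPO, PhI(OAc)2) takes the more open C16 alcohol and spares the C15 alcohol buried under H8, giving the hydroxy ketone F10.
- Hydrazine gives the hydrazone F11. N-bromosuccinimide with 2-tert-butyl-1,1,3,3-tetramethylguanidine (Barton vinyl halide synthesis) gives 23.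

**Step 13.**
- Risk: bromine may be lost if hydrogen adds to C16 first, because the β-bromo radical fragments. The second hydrogen transfer at C16 may also show poor facial selectivity.
- Fallback: it sets out from 23 and returns at 24, and separates the two reductions while replacing radical chemistry by syn addition on a metal.
- H2 with RhCl(PPh3)3 saturates only the isopropenyl group to give the isopropyl bromoalkene F12.
- H2 over PtO2 in EtOAc then adds both hydrogens to C16=C17 from the face opposite to the axial C10 methyl, which again leaves bromine equatorial.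

## Further compounds

F1 | step 8 | C6-(3-oxopropyl) tricyclic enone (side chain anti to C8; C16=O, C19 OH) | O=CCC[C@H]1C(=O)C=C2CC[C@]3(C)C(=O)CC[C@@](C)(O)[C@H]3[C@H]12
F2 | step 8 | tetracyclic diketo aldehyde (CHO on C4, drawn endo) | O=C[C@H]1C[C@@H]2[C@H]3[C@H]4[C@](C)(CC[C@@]31CC2=O)C(=O)CC[C@@]4(C)O
F3 | step 8 | tetracyclic diketo carboxylic acid (CO2H on C4, drawn endo) | OC(=O)[C@H]1C[C@@H]2[C@H]3[C@H]4[C@](C)(CC[C@@]31CC2=O)C(=O)CC[C@@]4(C)O
F4 | step 3 | (3R,4R)-4-hydroxy-2,4-dimethyl-3-[(trimethylsilyl)ethynyl]cyclohexan-1-one (C2 epimers) | C[Si](C)(C)C#C[C@H]1C(C)C(=O)CC[C@@]1(C)O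
F5 | step 3 | (3R,4R)-3-ethynyl-4-hydroxy-2,4-dimethylcyclohexan-1-one (C2 epimers) | C#C[C@H]1C(C)C(=O)CC[C@@]1(C)O
F6 | step 3 | (3S,4R)-3-ethenyl-4-hydroxy-2,4-dimethylcyclohexan-1-one (C2 epimers) | C=C[C@H]1C(C)C(=O)CC[C@@]1(C)O
F7 | step 5 | 3-[(1S,2S,3R)-2-ethenyl-1,3-dimethyl-6-oxo-3-(trimethylsilyloxy)cyclohexyl]propanal | C=C[C@H]1[C@](C)(CCC=O)C(=O)CC[C@@]1(C)O[Si](C)(C)C
F8 | step 5 | (2S,3S,4R)-2-(but-3-yn-1-yl)-3-ethenyl-4-hydroxy-2,4-dimethylcyclohexan-1-one | C=C[C@H]1[C@](C)(CCC#C)C(=O)CC[C@@]1(C)O
F9 | step 10 | tetracyclic triol (C15 exo OH, C16 equatorial OH, C19 OH; exo isopropenyl) | C=C(C)[C@@H]1C[C@@H]2[C@H]3[C@H]4[C@](C)(CC[C@@]31C[C@H]2O)[C@@H](O)CC[C@@]4(C)O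
F10 | step 10 | tetracyclic C16 ketone diol (C15 exo OH) | C=C(C)[C@@H]1C[C@@H]2[C@H]3[C@H]4[C@](C)(CC[C@@]31C[C@H]2O)C(=O)CC[C@@]4(C)O
F11 | step 10 | C16 hydrazone of F10 | C=C(C)[C@@H]1C[C@@H]2[C@H]3[C@H]4[C@](C)(CC[C@@]31C[C@H]2O)C(=NN)CC[C@@]4(C)O
F12 | step 13 | isopropyl bromoalkene diol (C16(Br)=C17) | CC(C)[C@@H]1C[C@@H]2[C@H]3[C@H]4[C@](C)(CC[C@@]31C[C@H]2O)C(Br)=CC[C@@]4(C)O
A1 | alternative 1 | (S)-Wieland–Miescher ketone | O=C1C=C2CCCC(=O)[C@@]2(C)CC1
A2 | alternative 1 | tricyclic keto tosylate (rings A, B, D; C13 bears CH(iPr)CH2OTs) | CC(C)[C@H](COS(=O)(=O)c1ccc(C)cc1)[C@@]23CC[C@]4(C)[C@@H](Br)CC[C@@](C)(O)[C@H]4[C@@H]2CC(=O)C3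
A3 | alternative 2 | norbornanol-fused (E,E)-cyclodeca-1,5-diene (C8=C19, C16=C9) | CC(C)[C@@H]1C[C@@H]2[C@H]3/C=C(C)/CC/C=C(C)/CC[C@@]31C[C@H]2O
A4 | alternative 3 | tricyclic diazoketone (rings A, B, C; C6 bears C(=O)CHN2, C13–H) | CC(C)[C@@H]1C[C@@H](C(=O)C=[N+]=[N-])[C@H]2[C@H]3[C@](C)(CC[C@H]12)[C@@H](Br)CC[C@@]3(C)O
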